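Readings and results are calculated for substances that don't exist; scatter was added.

In a one-step world the fraction of free monomer left tells the fraction made, and the wanted product keeps the whole of it. I test that on these runs by working with what is left.

| flask | free monomer | initiator | remark | time |
|---|---|---|---|---|
| midnight | 0.20 M | 10 mM | run made earlier |  |
| dusk | 0.20 M | 6.7 mM | run made earlier |  |
| noon | 0.20 M | 15 mM | run made earlier |  |
| alder | 0.20 M | 10 mM | a closed flask charged with all of it at once and left for 12 h | 12 h |
| ash | 0.20 M | 10 mM | plug flow through a tube for 12 h, no back-mixing | 12 h |
| oak | 0.20 M | 10 mM | one stirred flow tank at steady state, fed with the mixture as stated, mean residence time 12 h |  |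
| cedar | 0.20 M (fed, over 6.00 h) | 10 mM | a stirred flask in which free monomer is dosed at a steady rate over 6.00 h without added volume, worked up at 12 h | 12 h |

- midnight (time / h: monomer in chains / %, over-reaction product / %): 0.667: 2.1, 0.2; 2.00: 5.5, 0; 3.00: 7.7, 0; 5.00: 11.9, 0.4; 8.00: 17.7, 0.8; 10.0: 20.5, 0.7; 12.0: 23.7, 1.2
- dusk (time / h: monomer in chains / %, over-reaction product / %): 0.417: 0.9, 0.2; 1.00: 1.9, 0.1; 2.00: 4.2, 0.3; 3.00: 6.1, 0; 4.00: 8.3, 0.1; 6.00: 12.1, 0.2; 8.00: 15.1, 0
- noon (time / h: monomer in chains / %, over-reaction product / %): 0.417: 1.1, 0.3; 1.00: 3.4, 0; 2.00: 6.8, 0.4; 3.00: 9.7, 0.5; 4.00: 12.6, 0.1; 6.00: 16.9, 0.1; 8.00: 20.9, 0.4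

(standard deviation of a reading: 0.3 percentage points)

* the set-up with the highest share of monomer in chains in all that became monomer in chains or over-reaction product or isomer of the product, at the outlet or at the end ("none" if the first two lie within 2 percentage points) (alder / ash / oak / cedar / none)
* share of monomer in chains in all that became monomer in chains or over-reaction product or isomer of the product, at the outlet or at the end, alder
* share of monomer in chains in all that became monomer in chains or over-reaction product or isomer of the product, at the outlet or at the end, ash
* share of monomer in chains in all that became monomer in chains or over-reaction product or isomer of the product, at the outlet or at the end, oak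
* share of monomer in chains in all that became monomer in chains or over-reaction product or isomer of the product, at the outlet or at the end, cedar

- the stated concentrations are those of everything mixed, before any reaction; amounts are the same in each set-up
- the feed brings no volume worth counting
- the earlier runs were made in a closed, stirred flask

How fast does free monomer go? At 2.00 h the midnight run reads 5.5 % in chains, and the logarithm of what remains gives 0.0283 h⁻¹ for the clearance constant, the pseudo-first-order fraction of free monomer lost per hour. It is a reading, with that reading's scatter. Held steady, it leaves 71.2 % at 12 h, so 28.8 % has gone. Midnight then reads 23.7 % in chains and 1.2 % over-reaction product, which is 3.9 percentage points short. A reading scatters by 0.3 points, and the constant, taken from one early reading, carries that scatter enlarged to 12 h, so the gap is an estimate. I book that gap to isomer of the product, which nobody read. A fading initiator could bend the curve as well; these runs don't part the two, and I commit to the steady constant.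

What share do chains keep? Alder has midnight's charge, so I put its share at chains over gone, 82.3 %, and ash, a tube with the same history, matches it. What has gone in alder is about 6.00 h old on average, so chains fade at about 0.0324 h⁻¹.

How do the other flasks age their chains? Oak's outlet has the mean age 12 h, and a mixed tank with first-order fading keeps the reciprocal of one plus rate times age, 72.0 %. Cedar's dose centres on 3.00 h, so I take its mean age as about 4.50 h, younger than alder's, and by this estimate it keeps 86.4 %. In my reckoning cedar stands 4.1 points above alder, the margin is 2 points, so I name cedar.

The forecast differs from my reckoning, giving none as best, with alder 96 %, ash 96 %, oak 93.3 % and cedar 97 %, and saying: “Isomer was never seen, so I take it as negligible.”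

The flasks give alder 79.7 %, ash 79.7 %, oak 72.8 % and cedar 83.5 %, so cedar stands highest.

    initiator → 2 initiating radical (k = 0.00580 h⁻¹)
    free monomer + initiating radical → growing radical + monomer in chains (k = 39000 M⁻¹ s⁻¹)
    free monomer + growing radical → monomer in chains + growing radical, rate k3*[growing radical]*[free monomer] (k = 3.20 × 10⁶ M⁻¹ h⁻¹)
    2 growing radical → dead chain (k = 2.00 × 10⁸ M⁻¹ s⁻¹)
    monomer in chains → over-reaction product (k = 0.00600 h⁻¹)
    monomer in chains ⇌ isomer of the product (K = 1.00, k = 0.0360 h⁻¹)

In cedar at 12.0 h stand 3.17 % isomer of the product and 0.595 % over-reaction product beside 19.1 % in chains. The clearance constant, with the dose spread over 6.00 h and plain decay after it, leaves 77.6 % of the free monomer in cedar, and the flask holds 77 %. Cedar left until 50 h holds 27.3 % free monomer, where the same constant gives 26.5 %.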